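The route rests on disconnecting both bonds at the adjacent ring carbons C1 (side chain) and C2 (free OH) of the benzene ring: C1–C7 and C2–O. Because C2 is flanked by the C3 methoxy group and C1 only by C6–H, the ring is treated as a 3-methoxyaryne. In one operation the aryne made from a C2 chloride takes up the (S)-configured alkenyllithium alkoxide at C1 and, through borate oxidation, an oxygen at C2, giving the whole skeleton with C8 already set. The precursors are a regiodefined 4-chloro-3-methoxy-2-methylphenyl TIPS ether and (S)-2-bromo-6-methylhepta-1,5-dien-3-ol; four protecting-group and acylation steps finish the target.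

Key step: step 7

Remarks: ring atoms are numbered C1 (side chain), C2 (OH), C3 (OMe), C4 (Me), C5 (OAc), C6 (H); C7 is the alkene carbon on the ring and C8 the carbinol carbon. The borane of step 5 is defined by its origin from (+)-α-pinene, which fixes its handedness; the (S) outcome is assigned from the recalled facial preference of that reagent, and the mirror-image borane would be used if the opposite sense were found.

Step 1
Reactants: 1 2-methylbenzene-1,3-diol (2-methylresorcinol)
Product: 2 4-chloro-2-methylbenzene-1,3-diol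
Conditions: SO2Cl2 (1.0 equiv), Et2O, 0 °C → rt
Reagents that add atoms: sulfuryl chloride, O=S(=O)(Cl)Cl
Why: Electrophilic aromatic chlorination of a symmetric resorcinol, whose two activated positions are equivalent, can give only one monochloride, so the position of the halogen is not in doubt.

Step 2
Reactants: 2 4-chloro-2-methylbenzene-1,3-diol
Product: 3 6-chloro-2-methyl-3-[(triisopropylsilyl)oxy]phenol
Conditions: TIPSCl (1.05 equiv), imidazole, DMF, 0 °C → rt
Reagents that add atoms: chlorotriisopropylsilane, CC(C)[Si](Cl)(C(C)C)C(C)C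
Why: Sterically controlled O-silylation: the hydroxyl para to chlorine has one ortho substituent, whereas the other is flanked by methyl and chlorine and should react far more slowly with the bulky chlorosilane.

Step 3
Reactants: 3 6-chloro-2-methyl-3-[(triisopropylsilyl)oxy]phenol
Product: 4 (4-chloro-3-methoxy-2-methylphenoxy)triisopropylsilane
Conditions: MeI, K2CO3, acetone, 40 °C
Reagents that add atoms: iodomethane, CI
Why: Williamson etherification of the only remaining, relatively acidic ortho-chlorophenol; the aryl TIPS ether tolerates K2CO3 in acetone.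

Step 4
Reactants: 5 acrolein (prop-2-enal)
Product: 7 2-bromoprop-2-enal (2-bromoacrolein), via 2,3-dibromopropanal 6 (not isolated)
Conditions: Br2, CH2Cl2, −78 → 0 °C; then Et3N, 0 °C
Reagents that add atoms: bromine, BrBr
Why: Bromine addition to the enal followed by base-induced loss of HBr from the α-bromo aldehyde (E1cB elimination) is the standard preparation of this 2-bromo enal.

Step 5
Reactants: 7 2-bromoprop-2-enal
Product: 9 (S)-2-bromohexa-1,5-dien-3-ol, via borinate ester 8 (not isolated)
Conditions: (−)-Ipc2BOMe [from (+)-α-pinene], allylMgBr, Et2O, −78 °C → rt; then 7, −78 °C; aq NaOH, H2O2, 0 °C → rt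
Reagents that add atoms: allylmagnesium bromide, C=CC[Mg]Br
Why: Brown asymmetric allylboration through a chair transition state, in which the isopinocampheyl groups derived from (+)-α-pinene should direct allyl transfer to the aldehyde face that gives the (S)-carbinol (the sense that takes benzaldehyde to (S)-1-phenylbut-3-en-1-ol); this sets C8 of the target.

Step 6
Reactants: 9 (S)-2-bromohexa-1,5-dien-3-ol
Product: 10 (S)-2-bromo-6-methylhepta-1,5-dien-3-ol
Conditions: 2-methylbut-2-ene (excess), second-generation Grubbs catalyst (3 mol %), CH2Cl2, 40 °C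
Reagents that add atoms: 2-methylbut-2-ene, CC=C(C)C
Why: Olefin cross-metathesis of the monosubstituted alkene with excess 2-methylbut-2-ene installs the prenyl terminus, while the hindered, electron-poor 2-bromoalkene and the carbinol centre should remain untouched.

Step 7
Reactants: 4 (4-chloro-3-methoxy-2-methylphenoxy)triisopropylsilane; 10 (S)-2-bromo-6-methylhepta-1,5-dien-3-ol
Product: 15 (S)-2-(3-hydroxy-6-methylhepta-1,5-dien-2-yl)-6-methoxy-5-methyl-4-[(triisopropylsilyl)oxy]phenol, via dilithiated alkenyl alkoxide 11 (not isolated), via aryne 12 (not isolated), via C2-aryllithium adduct 13 (not isolated), via cyclic boronate 14 (not isolated)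
Conditions: 10 (1.5 equiv), t-BuLi (3 equiv per 10), Et2O/THF, −78 °C; 4, then LiTMP, −78 → −20 °C; B(OMe)3, −78 °C → rt; aq NaOH, H2O2, 0 °C
Reagents that add atoms: hydrogen peroxide, OO
Why: LiTMP removes C1–H, the only hydrogen ortho to chlorine in 4, and loss of LiCl gives aryne 12; the vinylic carbanion of 11 adds at C1 to form C1–C7 and leaves the charge on C2 (13), which B(OMe)3 captures as boronate 14 before alkaline H2O2 shifts the aryl group from boron to oxygen to form C2–O. The closest known reaction type is carbolithiation of 3-methoxyarynes generated from haloanisoles with electrophilic trapping of the ortho-lithiated adduct, followed by ordinary borate oxidation. No ring is closed in the product (the six-membered boronate ring of 14 is transient) and no stereocentre is created; C8 is carried through unchanged because it is present as a lithium alkoxide and no bond to it is broken. The step needs regioselective capture of the aryne, which the inductively withdrawing C3 methoxy group secures by making C1 the electrophilic terminus and stabilising the carbanion at C2, while C6–H exerts no opposing bias. It also needs a single aryne and a surviving nucleophile: chlorine at C2 has only C1–H beside it and does not undergo exchange with the alkenyllithium, the bulky non-coordinating TIPS ether keeps the base away from C6–H, and the alkoxide form of 11 prevents β-elimination to an allene.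

Step 8
Reactants: 15 (S)-2-(3-hydroxy-6-methylhepta-1,5-dien-2-yl)-6-methoxy-5-methyl-4-[(triisopropylsilyl)oxy]phenol
Product: 16 (S)-2-[3-methoxy-2-(methoxymethoxy)-4-methyl-5-[(triisopropylsilyl)oxy]phenyl]-6-methylhepta-1,5-dien-3-ol
Conditions: MOMCl, K2CO3, acetone, 0 °C → rt
Reagents that add atoms: chloromethyl methyl ether, COCCl
Why: Williamson-type O-alkylation in which K2CO3 ionises only the phenol, so the C8 alcohol should stay free.

Step 9
Reactants: 16 (S)-2-[3-methoxy-2-(methoxymethoxy)-4-methyl-5-[(triisopropylsilyl)oxy]phenyl]-6-methylhepta-1,5-dien-3-ol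
Product: 17 (S)-2-[3-methoxy-2-(methoxymethoxy)-4-methyl-5-[(triisopropylsilyl)oxy]phenyl]-6-methylhepta-1,5-dien-3-yl (Z)-2-methylbut-2-enoate
Conditions: angelic acid, 2,4,6-trichlorobenzoyl chloride, Et3N, toluene, rt; then 16, 75 °C
Reagents that add atoms: angelic acid [(Z)-2-methylbut-2-enoic acid], C/C=C(/C)C(=O)O
Why: Yamaguchi-type esterification through the 2,4,6-trichlorobenzoyl mixed anhydride without a nucleophilic catalyst, conditions under which the angeloyl group should be transferred without Z-to-E isomerisation and with retention at C8, since the C8–O bond is not broken.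

Step 10
Reactants: 17 (S)-2-[3-methoxy-2-(methoxymethoxy)-4-methyl-5-[(triisopropylsilyl)oxy]phenyl]-6-methylhepta-1,5-dien-3-yl (Z)-2-methylbut-2-enoate
Product: 19 (S)-2-[5-acetoxy-3-methoxy-2-(methoxymethoxy)-4-methylphenyl]-6-methylhepta-1,5-dien-3-yl (Z)-2-methylbut-2-enoate, via C5 phenol 18 (not isolated)
Conditions: TBAF, THF, 0 °C; then Ac2O, pyridine, 0 °C → rt
Reagents that add atoms: acetic anhydride, CC(=O)OC(C)=O
Why: Fluoride-mediated desilylation followed by in-flask O-acetylation of the liberated phenoxide, so the electron-rich C5 phenol is never isolated and the MOM ether ensures that only the C5 oxygen is acetylated.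

Step 11
Reactants: 19 (S)-2-[5-acetoxy-3-methoxy-2-(methoxymethoxy)-4-methylphenyl]-6-methylhepta-1,5-dien-3-yl (Z)-2-methylbut-2-enoate
Product: 21 (S)-2-(5-acetoxy-2-hydroxy-3-methoxy-4-methylphenyl)-6-methylhepta-1,5-dien-3-yl (Z)-2-methylbut-2-enoate, via aryl trimethylsilyl ether 20 (not isolated)
Conditions: TMSOTf, 2,2′-bipyridyl, CH2Cl2, 0 °C → rt; then H2O
Reagents that add atoms: none
Why: Silyl-triflate-mediated cleavage of an aryl MOM ether, which passes through the aryl trimethylsilyl ether that water hydrolyses; the non-protic conditions should spare both esters, the prenyl alkene and the allylic C8–O bond.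

Compound list
1 | 2-methylbenzene-1,3-diol (2-methylresorcinol) | Cc1c(O)cccc1O | starting material
2 | 4-chloro-2-methylbenzene-1,3-diol | Cc1c(O)ccc(Cl)c1O | intermediate
3 | 6-chloro-2-methyl-3-[(triisopropylsilyl)oxy]phenol | Cc1c(O[Si](C(C)C)(C(C)C)C(C)C)ccc(Cl)c1O | intermediate
4 | (4-chloro-3-methoxy-2-methylphenoxy)triisopropylsilane | COc1c(Cl)ccc(O[Si](C(C)C)(C(C)C)C(C)C)c1C | intermediate
5 | acrolein (prop-2-enal) | C=CC=O | starting material
6 | 2,3-dibromopropanal (racemic, not isolated) | O=CC(Br)CBr | intermediate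
7 | 2-bromoprop-2-enal (2-bromoacrolein) | C=C(Br)C=O | intermediate
8 | (S)-2-bromohexa-1,5-dien-3-yl bis(isopinocampheyl)borinate, Ipc groups from (+)-α-pinene (not isolated) | C=C(Br)[C@H](CC=C)OB([C@@H]1C[C@@H]2C[C@H]([C@H]1C)C2(C)C)[C@@H]1C[C@@H]2C[C@H]([C@H]1C)C2(C)C | intermediate
9 | (S)-2-bromohexa-1,5-dien-3-ol | C=C(Br)[C@H](CC=C)O | intermediate
10 | (S)-2-bromo-6-methylhepta-1,5-dien-3-ol | C=C(Br)[C@H](CC=C(C)C)O | intermediate
11 | lithium (S)-2-lithio-6-methylhepta-1,5-dien-3-olate (not isolated) | C=C([Li])[C@H](CC=C(C)C)O[Li] | intermediate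
12 | 3-methoxy-4-methyl-5-[(triisopropylsilyl)oxy]benzyne, the C1≡C2 aryne (not isolated) | COC1=C(C)C(O[Si](C(C)C)(C(C)C)C(C)C)=CC#C1 | intermediate
13 | lithium (S)-2-[2-lithio-3-methoxy-4-methyl-5-[(triisopropylsilyl)oxy]phenyl]-6-methylhepta-1,5-dien-3-olate (not isolated) | C=C(c1cc(O[Si](C(C)C)(C(C)C)C(C)C)c(C)c(OC)c1[Li])[C@H](CC=C(C)C)O[Li] | intermediate
14 | (3S)-1,8-dimethoxy-7-methyl-4-methylidene-3-(3-methylbut-2-en-1-yl)-6-[(triisopropylsilyl)oxy]-3,4-dihydro-1H-2,1-benzoxaborinine, boron bridging C2 and the C8 oxygen (not isolated) | C=C1c2cc(O[Si](C(C)C)(C(C)C)C(C)C)c(C)c(OC)c2B(OC)O[C@H]1CC=C(C)C | intermediate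
15 | (S)-2-(3-hydroxy-6-methylhepta-1,5-dien-2-yl)-6-methoxy-5-methyl-4-[(triisopropylsilyl)oxy]phenol | C=C(c1cc(O[Si](C(C)C)(C(C)C)C(C)C)c(C)c(OC)c1O)[C@H](CC=C(C)C)O | intermediate
16 | (S)-2-[3-methoxy-2-(methoxymethoxy)-4-methyl-5-[(triisopropylsilyl)oxy]phenyl]-6-methylhepta-1,5-dien-3-ol | C=C(c1cc(O[Si](C(C)C)(C(C)C)C(C)C)c(C)c(OC)c1OCOC)[C@H](CC=C(C)C)O | intermediate
17 | (S)-2-[3-methoxy-2-(methoxymethoxy)-4-methyl-5-[(triisopropylsilyl)oxy]phenyl]-6-methylhepta-1,5-dien-3-yl (Z)-2-methylbut-2-enoate | C=C(c1cc(O[Si](C(C)C)(C(C)C)C(C)C)c(C)c(OC)c1OCOC)[C@H](CC=C(C)C)OC(=O)/C(C)=C\C | intermediate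
18 | (S)-2-[5-hydroxy-3-methoxy-2-(methoxymethoxy)-4-methylphenyl]-6-methylhepta-1,5-dien-3-yl (Z)-2-methylbut-2-enoate (not isolated) | C=C(c1cc(O)c(C)c(OC)c1OCOC)[C@H](CC=C(C)C)OC(=O)/C(C)=C\C | intermediate
19 | (S)-2-[5-acetoxy-3-methoxy-2-(methoxymethoxy)-4-methylphenyl]-6-methylhepta-1,5-dien-3-yl (Z)-2-methylbut-2-enoate | C=C(c1cc(OC(C)=O)c(C)c(OC)c1OCOC)[C@H](CC=C(C)C)OC(=O)/C(C)=C\C | intermediate
20 | (S)-2-[5-acetoxy-3-methoxy-4-methyl-2-[(trimethylsilyl)oxy]phenyl]-6-methylhepta-1,5-dien-3-yl (Z)-2-methylbut-2-enoate (not isolated) | C=C(c1cc(OC(C)=O)c(C)c(OC)c1O[Si](C)(C)C)[C@H](CC=C(C)C)OC(=O)/C(C)=C\C | intermediate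
21 | (S)-2-(5-acetoxy-2-hydroxy-3-methoxy-4-methylphenyl)-6-methylhepta-1,5-dien-3-yl (Z)-2-methylbut-2-enoate | C=C(c1cc(OC(C)=O)c(C)c(OC)c1O)[C@H](CC=C(C)C)OC(=O)/C(C)=C\C | target

Total step count: 11 (steps 1–3 to chloride 4, steps 4–6 to bromide 10, convergent step 7, steps 8–11 to the target).
Longest linear sequence: 8 steps (steps 1–3 or 4–6, then 7–11).

Steps most likely to fail

Step 7. The C2 aryl anion may be quenched by proton transfer from the tetramethylpiperidine formed, or the alkenyllithium may be consumed as a base, before boron capture, so that C–C and C–O bond formation do not both occur. The fallback forms the two bonds separately by cross-coupling chemistry. It sets out from chloride 4, which would undergo Miyaura borylation (B2pin2, Pd(OAc)2, XPhos, KOAc, dioxane, 100 °C) to 2-[2-methoxy-3-methyl-4-[(triisopropylsilyl)oxy]phenyl]-4,4,5,5-tetramethyl-1,3,2-dioxaborolane F1. Oxidation (NaBO3, THF/H2O) would give 2-methoxy-3-methyl-4-[(triisopropylsilyl)oxy]phenol F2, and protection (MOMCl, K2CO3, acetone) would give [3-methoxy-4-(methoxymethoxy)-2-methylphenoxy]triisopropylsilane F3. Lithiation ortho to the MOM group at C1 (n-BuLi, TMEDA, THF, 0 °C) and borylation (B(OMe)3, then aqueous NH4Cl) would give [3-methoxy-2-(methoxymethoxy)-4-methyl-5-[(triisopropylsilyl)oxy]phenyl]boronic acid F4. Suzuki–Miyaura coupling of F4 with bromide 10 (Pd(PPh3)4, K2CO3, dioxane/H2O, 70 °C) would rejoin the route at MOM ether 16.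

Step 6. The ruthenium carbene may be deactivated by the 2-bromoalkene, or the terminal double bond may migrate, so that conversion to the prenyl terminus stays incomplete. The fallback postpones the metathesis until the bromoalkene is gone. It sets out from alcohol 9, which would be taken through the aryne coupling of step 7 with chloride 4 to give (S)-2-(3-hydroxyhexa-1,5-dien-2-yl)-6-methoxy-5-methyl-4-[(triisopropylsilyl)oxy]phenol F5. Cross-metathesis of F5 with 2-methylbut-2-ene (second-generation Hoveyda–Grubbs catalyst, CH2Cl2, 40 °C) would then return to the route at diol 15.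

Step 9. The activated angeloyl unit may isomerise to the E (tigloyl) geometry, or acylation of the hindered allylic alcohol may be too slow. The fallback builds the Z double bond after the ester bond. It sets out from alcohol 16, which would be acylated with 2-[bis(2,2,2-trifluoroethoxy)phosphoryl]propanoic acid (DCC, catalytic DMAP, CH2Cl2) to (S)-2-[3-methoxy-2-(methoxymethoxy)-4-methyl-5-[(triisopropylsilyl)oxy]phenyl]-6-methylhepta-1,5-dien-3-yl 2-[bis(2,2,2-trifluoroethoxy)phosphoryl]propanoate F6 (epimers at the phosphorus-bearing carbon). Still–Gennari olefination of F6 with acetaldehyde (KHMDS, 18-crown-6, THF, −78 °C) would return to the route at angelate 17.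

Further compounds
F1 | step 7 | 2-[2-methoxy-3-methyl-4-[(triisopropylsilyl)oxy]phenyl]-4,4,5,5-tetramethyl-1,3,2-dioxaborolane | COc1c(B2OC(C)(C)C(C)(C)O2)ccc(O[Si](C(C)C)(C(C)C)C(C)C)c1C
F2 | step 7 | 2-methoxy-3-methyl-4-[(triisopropylsilyl)oxy]phenol | COc1c(O)ccc(O[Si](C(C)C)(C(C)C)C(C)C)c1C
F3 | step 7 | [3-methoxy-4-(methoxymethoxy)-2-methylphenoxy]triisopropylsilane | COCOc1ccc(O[Si](C(C)C)(C(C)C)C(C)C)c(C)c1OC
F4 | step 7 | [3-methoxy-2-(methoxymethoxy)-4-methyl-5-[(triisopropylsilyl)oxy]phenyl]boronic acid | COCOc1c(B(O)O)cc(O[Si](C(C)C)(C(C)C)C(C)C)c(C)c1OC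
F5 | step 6 | (S)-2-(3-hydroxyhexa-1,5-dien-2-yl)-6-methoxy-5-methyl-4-[(triisopropylsilyl)oxy]phenol | C=C(c1cc(O[Si](C(C)C)(C(C)C)C(C)C)c(C)c(OC)c1O)[C@H](CC=C)O
F6 | step 9 | (S)-2-[3-methoxy-2-(methoxymethoxy)-4-methyl-5-[(triisopropylsilyl)oxy]phenyl]-6-methylhepta-1,5-dien-3-yl 2-[bis(2,2,2-trifluoroethoxy)phosphoryl]propanoate | C=C(c1cc(O[Si](C(C)C)(C(C)C)C(C)C)c(C)c(OC)c1OCOC)[C@H](CC=C(C)C)OC(=O)C(C)P(=O)(OCC(F)(F)F)OCC(F)(F)F
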